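**Plan**

- Retrosynthesis: the 7-O-allyl group is cut first, then ring D at C5'–C4'' and O–C2'' (catechol flavan 14 plus 3-methylbut-2-enal), then O1–C2 of ring C, then C3–C4 (aldol), and last the C2'–prenyl bond (Claisen shift of a tert-prenyl ether).
- Forward: the ring B ketone is prenylated at C2', joined to the ring A aldehyde through C3–C4, reduced, closed to ring C through O1–C2, and ring D is annulated last.
- Stereochemistry: the only stereocenter, C2, comes from a ruthenium/(R,R)-TsDPEN transfer hydrogenation that should give the (R)-carbinol, which the Mitsunobu closure inverts to (2S).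
- Enabling feature: ring B is numbered C1' (on flavan C2), C2' (prenyl), C3' (OH), C4' (OH, later the oxygen of ring D), C5' (H), C6' (H). In the catechol only the C4' hydroxyl has a free ortho carbon (C5'), because C2' is occupied, so the annulation O–C2''–C3''–C4''–C5' can give one chromene only.

Key step: step 12

Remark on the chemistry: the C7 oxygen is carried as an allyl ether, because this group has to pass through hydroxide (step 7), acid (step 11) and hot titanium alkoxide (step 12) and must then leave without acid. All work with catechol 14 is done under argon.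

**Route**

Step 1
Reactants: 1 2-methylbut-3-en-2-ol
Product: 2 tert-butyl 2-methylbut-3-en-2-yl carbonate
Conditions: n-BuLi, THF, −78 °C to 0 °C; Boc2O, 0 °C to rt
Reagents that add atoms: di-tert-butyl dicarbonate, CC(C)(C)OC(=O)OC(=O)OC(C)(C)C
Why: O-acylation of the lithium alkoxide of the tertiary alcohol (carbonate formation) should give the mixed carbonate that later serves as the tert-prenyl donor.

Step 2
Reactants: 3 3,4-dihydroxyacetophenone
Product: 4 1-[3-hydroxy-4-(methoxymethoxy)phenyl]ethanone
Conditions: MOMCl (1.05 equiv), K2CO3 (1.1 equiv), acetone, 0 °C to rt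
Reagents that add atoms: chloromethyl methyl ether, COCCl
Why: Williamson-type etherification under weak base should alkylate the more acidic 4-hydroxyl, whose phenoxide is conjugated with the para acetyl group, and leave the 3-hydroxyl free.

Step 3
Reactants: 4 1-[3-hydroxy-4-(methoxymethoxy)phenyl]ethanone; 2 tert-butyl 2-methylbut-3-en-2-yl carbonate
Product: 5 1-[4-(methoxymethoxy)-3-(2-methylbut-3-en-2-yloxy)phenyl]ethanone
Conditions: Pd(PPh3)4 (3 mol %), 4 Å MS, THF, 0 °C to rt
Reagents that add atoms: none
Why: Tsuji–Trost O-allylation, in which zerovalent palladium ionizes carbonate 2 with loss of CO2, the tert-butoxide formed deprotonates the phenol, and the phenoxide attacks the more substituted terminus of the 1,1-dimethylallyl palladium complex under kinetic control.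

Step 4
Reactants: 5 1-[4-(methoxymethoxy)-3-(2-methylbut-3-en-2-yloxy)phenyl]ethanone
Product: 6 1-[3-hydroxy-4-(methoxymethoxy)-2-(3-methylbut-2-enyl)phenyl]ethanone
Conditions: N,N-diethylaniline, 130 °C, argon
Reagents that add atoms: none
Why: aromatic Claisen rearrangement, whose [3,3] shift goes to C2, the only hydrogen-bearing carbon ortho to the ether oxygen (C4 carries the MOM ether), and turns the 1,1-dimethylallyl group into the 3-methylbut-2-enyl group before tautomerization restores the phenol.

Step 5
Reactants: 6 1-[3-hydroxy-4-(methoxymethoxy)-2-(3-methylbut-2-enyl)phenyl]ethanone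
Product: 7 1-[3,4-bis(methoxymethoxy)-2-(3-methylbut-2-enyl)phenyl]ethanone
Conditions: MOMCl, K2CO3, DMF, 0 °C to rt
Reagents that add atoms: chloromethyl methyl ether, COCCl
Why: Williamson-type etherification of the hindered phenol, so that no free hydroxyl on this ring enters the aldol and Mitsunobu steps.

Step 6
Reactants: 8 2,4-dihydroxybenzaldehyde
Product: 9 4-(allyloxy)-2-hydroxybenzaldehyde
Conditions: allyl bromide (1.05 equiv), K2CO3 (1.0 equiv), acetone, rt to 40 °C
Reagents that add atoms: allyl bromide, C=CCBr
Why: selective Williamson etherification, because the 2-hydroxyl is tied up in a hydrogen bond to the formyl group and the 4-hydroxyl is the one alkylated.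

Step 7
Reactants: 7 1-[3,4-bis(methoxymethoxy)-2-(3-methylbut-2-enyl)phenyl]ethanone; 9 4-(allyloxy)-2-hydroxybenzaldehyde
Product: 10 (E)-3-[4-(allyloxy)-2-hydroxyphenyl]-1-[3,4-bis(methoxymethoxy)-2-(3-methylbut-2-enyl)phenyl]prop-2-en-1-one
Conditions: KOH (50 % aq.), EtOH, rt; AcOH to pH 7
Reagents that add atoms: none
Why: Claisen–Schmidt condensation, in which the methyl ketone enolate adds to the aldehyde and E1cB loss of water gives the (E)-enone, while the MOM, allyl and prenyl groups are stable to hydroxide.

Step 8
Reactants: 10 (E)-3-[4-(allyloxy)-2-hydroxyphenyl]-1-[3,4-bis(methoxymethoxy)-2-(3-methylbut-2-enyl)phenyl]prop-2-en-1-one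
Product: 11 3-[4-(allyloxy)-2-hydroxyphenyl]-1-[3,4-bis(methoxymethoxy)-2-(3-methylbut-2-enyl)phenyl]propan-1-one
Conditions: [(Ph3P)CuH]6 (0.4 equiv), H2O (5 equiv), toluene, rt, argon
Reagents that add atoms: none
Why: conjugate reduction with the phosphine copper hydride hexamer, which delivers hydride only to the β-carbon of the enone while water protonates the copper enolate, so the prenyl and allyl olefins and the carbonyl group should stay.

Step 9
Reactants: 11 3-[4-(allyloxy)-2-hydroxyphenyl]-1-[3,4-bis(methoxymethoxy)-2-(3-methylbut-2-enyl)phenyl]propan-1-one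
Product: 12 (1R)-3-[4-(allyloxy)-2-hydroxyphenyl]-1-[3,4-bis(methoxymethoxy)-2-(3-methylbut-2-enyl)phenyl]propan-1-ol
Conditions: RuCl[(R,R)-TsDPEN](p-cymene) (2 mol %), HCO2H/Et3N (5:2), EtOAc, 30 °C
Reagents that add atoms: none
Why: Noyori-type asymmetric transfer hydrogenation, in which the (R,R)-TsDPEN ruthenium hydride reduces the ketone through a six-membered outer-sphere transition state with the aryl group held by a CH–π contact to the cymene ligand, which should set the carbinol center as (R) as it does for acetophenone-type aryl alkyl ketones.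

Step 10
Reactants: 12 (1R)-3-[4-(allyloxy)-2-hydroxyphenyl]-1-[3,4-bis(methoxymethoxy)-2-(3-methylbut-2-enyl)phenyl]propan-1-ol
Product: 13 (2S)-7-(allyloxy)-2-[3,4-bis(methoxymethoxy)-2-(3-methylbut-2-enyl)phenyl]chroman
Conditions: PPh3, DIAD, THF, 0 °C to rt
Reagents that add atoms: none
Why: intramolecular Mitsunobu etherification (6-exo-tet), in which the ring A phenol displaces the oxyphosphonium group with inversion, so that the (R)-carbinol should give the (2S) center, low temperature keeping the electron-rich benzylic carbon on the SN2 path.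

Step 11
Reactants: 13 (2S)-7-(allyloxy)-2-[3,4-bis(methoxymethoxy)-2-(3-methylbut-2-enyl)phenyl]chroman
Product: 14 (2S)-7-(allyloxy)-3',4'-dihydroxy-2'-(3-methylbut-2-enyl)flavan
Conditions: HCl (1.25 M in MeOH), THF, 0 °C to rt, argon
Reagents that add atoms: none
Why: acid-catalysed acetal exchange with methanol should remove both MOM groups as dimethoxymethane at room temperature, conditions that an aryl allyl ether tolerates and that ortho-prenylphenols commonly survive.

Step 12
Reactants: 14 (2S)-7-(allyloxy)-3',4'-dihydroxy-2'-(3-methylbut-2-enyl)flavan; 15 3-methylbut-2-enal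
Product: 18 kazinol B 7-O-allyl ether, via titanium catecholate 16 (not isolated), via ortho-quinone methide 17 (not isolated)
Conditions: Ti(OEt)4 (1.1 equiv), toluene, 110 °C, EtOH distilled off; then 15 (2.5 equiv), toluene, 110 °C, argon; aq. NH4Cl
Reagents that add atoms: none
Why: Ti(OEt)4 turns the catechol of 14 into titanium catecholate 16, the tetravalent titanium binds the carbonyl oxygen of 15 and delivers its carbonyl carbon to C5', the ortho carbon of the C4' oxygen, and loss of the titanium-bound oxygen from the benzylic titanate gives ortho-quinone methide 17 (C4'=O, C5'=C4'', C3''=C2''). A thermally allowed disrotatory oxa-6π electrocyclization of 17 then forms the O–C2'' bond, closes ring D as a 2H-pyran and restores the aromaticity of ring B, which drives the sequence. The closest known reaction type is the titanium alkoxide or amine mediated condensation of phenols with 3-methylbut-2-enal to 2,2-dimethyl-2H-chromenes, an ortho-selective hydroxyalkylation followed by electrocyclization. No stereocenter is created, since C2'' carries two methyl groups, and C2 should stay intact because the aryloxide medium is not acidic, so the C2–O1 bond does not ionize and the ortho-prenylphenol does not close to a chroman. The step needs regioselectivity among the aromatic positions: C5' is the only unsubstituted carbon ortho to either catechol oxygen because prenyl fills C2', inner-sphere delivery from the metal aryloxide avoids C6', and ring A has no free hydroxyl (O1 and the 7-O-allyl ether cannot form an aryloxide) and stays out.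

Step 13
Reactants: 18 kazinol B 7-O-allyl ether
Product: 19 kazinol B
Conditions: Pd(PPh3)4 (5 mol %), morpholine (5 equiv), THF, rt, argon
Reagents that add atoms: none
Why: Tsuji–Trost deallylation, in which zerovalent palladium ionizes the primary allyl aryl ether and morpholine traps the allyl group, while the hindered tertiary allylic ether of ring D, the prenyl group and the C2 stereocenter should not be touched.

**Compound list**

1 | 2-methylbut-3-en-2-ol | CC(C)(O)C=C | starting material
2 | tert-butyl 2-methylbut-3-en-2-yl carbonate | C=CC(C)(C)OC(=O)OC(C)(C)C | intermediate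
3 | 3,4-dihydroxyacetophenone | CC(=O)c1ccc(O)c(O)c1 | starting material
4 | 1-[3-hydroxy-4-(methoxymethoxy)phenyl]ethanone | CC(=O)c1ccc(OCOC)c(O)c1 | intermediate
5 | 1-[4-(methoxymethoxy)-3-(2-methylbut-3-en-2-yloxy)phenyl]ethanone | CC(=O)c1ccc(OCOC)c(OC(C)(C)C=C)c1 | intermediate
6 | 1-[3-hydroxy-4-(methoxymethoxy)-2-(3-methylbut-2-enyl)phenyl]ethanone | CC(=O)c1ccc(OCOC)c(O)c1CC=C(C)C | intermediate
7 | 1-[3,4-bis(methoxymethoxy)-2-(3-methylbut-2-enyl)phenyl]ethanone | CC(=O)c1ccc(OCOC)c(OCOC)c1CC=C(C)C | intermediate
8 | 2,4-dihydroxybenzaldehyde | O=Cc1ccc(O)cc1O | starting material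
9 | 4-(allyloxy)-2-hydroxybenzaldehyde | O=Cc1ccc(OCC=C)cc1O | intermediate
10 | (E)-3-[4-(allyloxy)-2-hydroxyphenyl]-1-[3,4-bis(methoxymethoxy)-2-(3-methylbut-2-enyl)phenyl]prop-2-en-1-one | C=CCOc1ccc(/C=C/C(=O)c2ccc(OCOC)c(OCOC)c2CC=C(C)C)c(O)c1 | intermediate
11 | 3-[4-(allyloxy)-2-hydroxyphenyl]-1-[3,4-bis(methoxymethoxy)-2-(3-methylbut-2-enyl)phenyl]propan-1-one | C=CCOc1ccc(CCC(=O)c2ccc(OCOC)c(OCOC)c2CC=C(C)C)c(O)c1 | intermediate
12 | (1R)-3-[4-(allyloxy)-2-hydroxyphenyl]-1-[3,4-bis(methoxymethoxy)-2-(3-methylbut-2-enyl)phenyl]propan-1-ol | C=CCOc1ccc(CC[C@@H](O)c2ccc(OCOC)c(OCOC)c2CC=C(C)C)c(O)c1 | intermediate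
13 | (2S)-7-(allyloxy)-2-[3,4-bis(methoxymethoxy)-2-(3-methylbut-2-enyl)phenyl]chroman | C=CCOc1ccc2CC[C@@H](c3ccc(OCOC)c(OCOC)c3CC=C(C)C)Oc2c1 | intermediate
14 | (2S)-7-(allyloxy)-3',4'-dihydroxy-2'-(3-methylbut-2-enyl)flavan | C=CCOc1ccc2CC[C@@H](c3ccc(O)c(O)c3CC=C(C)C)Oc2c1 | intermediate
15 | 3-methylbut-2-enal | CC(C)=CC=O | starting material
16 | diethoxytitanium 3',4'-catecholate of 14, drawn as the idealized monomer | C=CCOc1ccc2CC[C@@H](c3ccc4O[Ti](OCC)(OCC)Oc4c3CC=C(C)C)Oc2c1 | intermediate
17 | ortho-quinone methide of ring B: C4' carbonyl, (Z)-3-methylbut-2-enylidene on C5', C3' hydroxyl, C2' prenyl, (2S)-7-(allyloxy)chroman-2-yl on C1' | CC(C)=C/C=C1/C=C([C@@H]2CCc3ccc(OCC=C)cc3O2)C(CC=C(C)C)=C(O)C1=O | intermediate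
18 | kazinol B 7-O-allyl ether | CC(C)=CCc1c([C@@H]2CCc3ccc(OCC=C)cc3O2)cc2c(c1O)OC(C)(C)C=C2 | intermediate
19 | kazinol B | CC(C)=CCc1c([C@@H]2CCc3ccc(O)cc3O2)cc2c(c1O)OC(C)(C)C=C2 | target

**Count**

Total step count: 13.
Longest linear sequence: 11 steps (from 3 through steps 2, 3, 4, 5, 7, 8, 9, 10, 11, 12 and 13).

**Steps most likely to fail**

1. Step 12. The chelating catechol may hold the titanium so firmly that carbon–carbon bond formation at C5' stalls, or the enal may oligomerize before it is captured. The fallback sets out from 14 and uses a propargyl ether rearrangement in place of the aldehyde condensation. Copper-catalysed O-alkylation with 3-chloro-3-methylbut-1-yne (CuCl2·2H2O cat., DBU, MeCN, 0 °C) should favor the less hindered C4' hydroxyl and give (2S)-7-(allyloxy)-3'-hydroxy-4'-(2-methylbut-3-yn-2-yloxy)-2'-(3-methylbut-2-enyl)flavan F1. Heating F1 in N,N-diethylaniline at 140 °C should bring about the aryl propargyl Claisen rearrangement to C5', a 1,5-hydrogen shift and the same oxa-6π closure, and the route is rejoined at 18.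

2. Step 11. Protic acid may add the freed C3' hydroxyl across the prenyl olefin (chroman formation) or ionize the C2–O1 bond and erode the stereocenter. The fallback sets out from 13 and exchanges the acetals for silyl groups under buffered aprotic conditions. TMSOTf and 2,2'-bipyridyl in CH2Cl2 at 0 °C should convert both aryl MOM ethers into (2S)-7-(allyloxy)-3',4'-bis(trimethylsilyloxy)-2'-(3-methylbut-2-enyl)flavan F2. Neutral aqueous methanol then removes the silyl groups, and the route is rejoined at 14.

3. Step 3. The palladium catalyst may ionize the electron-poor aryl tert-prenyl ether again, so that the material drifts to the linear prenyl ether or to C-allylated products. The fallback sets out from 4 and builds the ether without a π-allyl intermediate. Copper-catalysed propargylation with 3-chloro-3-methylbut-1-yne (CuCl2·2H2O cat., DBU, MeCN, 0 °C) should give 1-[4-(methoxymethoxy)-3-(2-methylbut-3-yn-2-yloxy)phenyl]ethanone F3. Semi-hydrogenation of the alkyne (H2, Pd/CaCO3 poisoned with Pb(OAc)2, quinoline, EtOAc, rt) then returns the route to 5.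

**Further compounds**

F1 | step 12 | (2S)-7-(allyloxy)-3'-hydroxy-4'-(2-methylbut-3-yn-2-yloxy)-2'-(3-methylbut-2-enyl)flavan | C=CCOc1ccc2CC[C@@H](c3ccc(OC(C)(C)C#C)c(O)c3CC=C(C)C)Oc2c1
F2 | step 11 | (2S)-7-(allyloxy)-3',4'-bis(trimethylsilyloxy)-2'-(3-methylbut-2-enyl)flavan | C=CCOc1ccc2CC[C@@H](c3ccc(O[Si](C)(C)C)c(O[Si](C)(C)C)c3CC=C(C)C)Oc2c1
F3 | step 3 | 1-[4-(methoxymethoxy)-3-(2-methylbut-3-yn-2-yloxy)phenyl]ethanone | CC(=O)c1ccc(OCOC)c(OC(C)(C)C#C)c1
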